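**Retrosynthetic overview**

1. Quinone ring numbering: C1 (C=O, between C2 and C6), C2 (OAc), C3 (4-hydroxyphenyl), C4 (C=O), C5 (H), C6 (4-hydroxyphenyl). The strategy rests on the oxygens at C2 and C4 being meta to each other with the aryl-bearing C3 between them, while C1, para to C4, carries no other substituent; the ring is therefore a 2,5-diarylresorcinol oxidised at its free para carbon.
2. Late stage: the target comes from acetylation and desilylation of the 2-hydroxyquinone, which comes from para-oxidation (at C1) of a 2,5-diaryl-3-silyloxyphenol with its free OH on C4 and its silyl ether on C2.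
3. Key disconnection: the central ring, the only ring formed, is built by a Danheiser benzannulation of a 3-arylcyclobutenone (C4, C1, C6, C5) with an aryl siloxyalkyne (C3, C2). Bonds C3–C4 and C1–C2 come from the ketene–alkyne [2+2] step and C4–C5 from the 6π closure.
4. Both partners derive from one building block, O-silylated 4-ethynylphenol: dichloroketene cycloaddition and dechlorination give the cyclobutenone; acetylide oxygenation and O-silylation give the siloxyalkyne.

Key step: step 5

Remark: the target has no stereocentre; TBS = tert-butyldimethylsilyl, TIPS = triisopropylsilyl.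

**Route**

Step 1
Reactants: 1 4-ethynylphenol
Product: 2 tert-butyl(4-ethynylphenoxy)dimethylsilane
Conditions: TBSCl, imidazole, DMF, 0 → 23 °C
Reagents that add atoms: tert-butyldimethylsilyl chloride, CC(C)(C)[Si](C)(C)Cl
Why: Imidazole-mediated O-silylation of a phenol is routine and leaves the terminal alkyne untouched.

Step 2
Reactants: 2 tert-butyl(4-ethynylphenoxy)dimethylsilane
Product: 5 1-[4-(tert-butyldimethylsilyloxy)phenyl]-2-(triisopropylsilyloxy)acetylene, via lithium acetylide 3 (not isolated), via lithium ynolate 4 (not isolated)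
Conditions: LiN(SiMe3)2 (2.2 equiv), THF, −78 °C; t-BuOOH (anhydrous, in decane), −78 → 0 °C; TIPSOTf, −78 → 0 °C
Reagents that add atoms: tert-butyl hydroperoxide, CC(C)(C)OO; triisopropylsilyl trifluoromethanesulfonate, CC(C)[Si](OS(=O)(=O)C(F)(F)F)(C(C)C)C(C)C
Why: Oxygen transfer from the oxenoid lithium tert-butyl peroxide to a lithium acetylide gives the lithium ynolate, which the bulky silyl triflate silylates on oxygen (acetylide oxidation/ynolate O-silylation, an established siloxyalkyne synthesis for arylacetylenes), and the non-nucleophilic amide base spares the aryl silyl ether.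

Step 3
Reactants: 2 tert-butyl(4-ethynylphenoxy)dimethylsilane; 6 trichloroacetyl chloride
Product: 8 4,4-dichloro-3-[4-(tert-butyldimethylsilyloxy)phenyl]cyclobut-2-en-1-one, via dichloroketene 7 (not isolated)
Conditions: Zn(Cu) couple, Et2O/DME, 23 → 35 °C, slow addition of 6
Reagents that add atoms: none
Why: Dichloroketene generated by zinc dechlorination of 6 undergoes the known [2+2] ketene–alkyne cycloaddition, its carbonyl carbon bonding to the terminal alkyne carbon so that the aryl group ends up at C3 of the cyclobutenone, while DME ties up ZnCl2.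

Step 4
Reactants: 8 4,4-dichloro-3-[4-(tert-butyldimethylsilyloxy)phenyl]cyclobut-2-en-1-one
Product: 9 3-[4-(tert-butyldimethylsilyloxy)phenyl]cyclobut-2-en-1-one
Conditions: Zn dust, AcOH, TMEDA, EtOH, 0 → 23 °C
Reagents that add atoms: none
Why: Zinc-mediated reductive dechlorination of an α,α-dichloroketone in buffered acetic acid removes both chlorines through zinc enolates without touching the enone or the aryl silyl ether.

Step 5
Reactants: 9 3-[4-(tert-butyldimethylsilyloxy)phenyl]cyclobut-2-en-1-one; 5 1-[4-(tert-butyldimethylsilyloxy)phenyl]-2-(triisopropylsilyloxy)acetylene (1.3 equiv)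
Product: 14 2,5-bis[4-(tert-butyldimethylsilyloxy)phenyl]-3-(triisopropylsilyloxy)phenol, via aryl vinylketene 10 (not isolated), via vinylcyclobutenone 11 (not isolated), via dienylketene 12 (not isolated), via cyclohexadienone 13 (not isolated)
Conditions: PhMe (degassed), 80 °C, then 110 °C
Reagents that add atoms: none
Why: Thermal 4π electrocyclic opening of 9 gives vinylketene 10, which adds [2+2] to the electron-rich siloxyalkyne 5 to give vinylcyclobutenone 11 (bonds C3–C4 and C1–C2); a second, reversible 4π opening gives dienylketene 12, whose cis isomer is drained by ring closure to dienone 13, and enolisation gives the phenol. The closest known reaction type is the Danheiser benzannulation of 3-substituted cyclobutenones with siloxyalkynes, which delivers resorcinol monosilyl ethers. The only ring closed is the central six-membered carbocycle, by thermal disrotatory 6π electrocyclisation between the ketene carbon C4 and the terminal methylene C5. No stereocentre remains in the product; the one in 11 is racemic and is destroyed on ring opening. The selectivity needed is the orientation of the [2+2] step, in which the aryl-bearing alkyne carbon must bond to the ketene carbonyl carbon; oxygen lone-pair donation in 5 makes the carbon remote from oxygen the nucleophile toward the electrophilic ketene carbon. A slight excess of 5 should limit ketene dimerisation and acylation of the product phenol by the ketene.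

Step 6
Reactants: 14 2,5-bis[4-(tert-butyldimethylsilyloxy)phenyl]-3-(triisopropylsilyloxy)phenol
Product: 15 3,6-bis[4-(tert-butyldimethylsilyloxy)phenyl]-2-(triisopropylsilyloxy)-1,4-benzoquinone
Conditions: (KSO3)2NO (2.5 equiv), aq. KH2PO4, Bu4NHSO4 (cat.), CH2Cl2/H2O, 23 °C
Reagents that add atoms: potassium nitrosodisulfonate, [K+].[K+].[O]N(S(=O)(=O)[O-])S(=O)(=O)[O-]
Why: In the Teuber oxidation the nitroxyl radical abstracts the phenolic hydrogen, a second equivalent couples at the only free para carbon (C1) and loss of imidodisulfonate gives the para-quinone, while the buffered two-phase medium spares all three silyl ethers.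

Step 7
Reactants: 15 3,6-bis[4-(tert-butyldimethylsilyloxy)phenyl]-2-(triisopropylsilyloxy)-1,4-benzoquinone
Product: 16 2-hydroxy-3,6-bis[4-(tert-butyldimethylsilyloxy)phenyl]-1,4-benzoquinone
Conditions: aq. HCl (1 M), THF, 23 °C
Reagents that add atoms: none
Why: The ring-bound silyloxy group is a vinylogous silyl ester and is hydrolysed by dilute aqueous acid much faster than the acid-resistant aryl silyl ethers (selective silyl ester hydrolysis).

Step 8
Reactants: 16 2-hydroxy-3,6-bis[4-(tert-butyldimethylsilyloxy)phenyl]-1,4-benzoquinone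
Product: 17 2-acetoxy-3,6-bis[4-(tert-butyldimethylsilyloxy)phenyl]-1,4-benzoquinone
Conditions: Ac2O, pyridine, CH2Cl2, 0 °C
Reagents that add atoms: acetic anhydride, CC(=O)OC(C)=O
Why: O-acetylation of the acidic enolic hydroxyl of a hydroxyquinone with acetic anhydride and pyridine is standard, and the 2-acetoxy-1,4-quinone is the only para-quinone acetate that can form.

Step 9
Reactants: 17 2-acetoxy-3,6-bis[4-(tert-butyldimethylsilyloxy)phenyl]-1,4-benzoquinone
Product: 18 neonambiquinone A, 2-acetoxy-3,6-bis(4-hydroxyphenyl)-1,4-benzoquinone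
Conditions: HF·pyridine, THF, 0 → 23 °C; quench into cold pH 6 phosphate buffer
Reagents that add atoms: none
Why: Fluoride-driven cleavage of the aryl silyl ethers in an acidic, anhydrous medium, where the pyridine is protonated, offers no base or free nucleophile that could cleave or transfer the labile enol acetate.

**Compound list**

1 | 4-ethynylphenol | C#Cc1ccc(O)cc1 | starting material
2 | tert-butyl(4-ethynylphenoxy)dimethylsilane | C#Cc1ccc(O[Si](C)(C)C(C)(C)C)cc1 | intermediate
3 | lithium [4-(tert-butyldimethylsilyloxy)phenyl]acetylide | [Li+].[C-]#Cc1ccc(O[Si](C)(C)C(C)(C)C)cc1 | intermediate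
4 | lithium 2-[4-(tert-butyldimethylsilyloxy)phenyl]ethynolate (lithium ynolate) | [Li+].[O-]C#Cc1ccc(O[Si](C)(C)C(C)(C)C)cc1 | intermediate
5 | 1-[4-(tert-butyldimethylsilyloxy)phenyl]-2-(triisopropylsilyloxy)acetylene | CC(C)[Si](OC#Cc1ccc(O[Si](C)(C)C(C)(C)C)cc1)(C(C)C)C(C)C | intermediate
6 | trichloroacetyl chloride | O=C(Cl)C(Cl)(Cl)Cl | starting material
7 | dichloroketene | O=C=C(Cl)Cl | intermediate
8 | 4,4-dichloro-3-[4-(tert-butyldimethylsilyloxy)phenyl]cyclobut-2-en-1-one | O=C1C=C(c2ccc(O[Si](C)(C)C(C)(C)C)cc2)C1(Cl)Cl | intermediate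
9 | 3-[4-(tert-butyldimethylsilyloxy)phenyl]cyclobut-2-en-1-one | O=C1C=C(c2ccc(O[Si](C)(C)C(C)(C)C)cc2)C1 | intermediate
10 | 3-[4-(tert-butyldimethylsilyloxy)phenyl]buta-1,3-dien-1-one (aryl vinylketene) | O=C=CC(=C)c1ccc(O[Si](C)(C)C(C)(C)C)cc1 | intermediate
11 | 2-[4-(tert-butyldimethylsilyloxy)phenyl]-4-{1-[4-(tert-butyldimethylsilyloxy)phenyl]vinyl}-3-(triisopropylsilyloxy)cyclobut-2-en-1-one (racemic) | O=C1C(c2ccc(O[Si](C)(C)C(C)(C)C)cc2)=C(O[Si](C(C)C)(C(C)C)C(C)C)C1C(=C)c1ccc(O[Si](C)(C)C(C)(C)C)cc1 | intermediate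
12 | (3E)-2,5-bis[4-(tert-butyldimethylsilyloxy)phenyl]-3-(triisopropylsilyloxy)hexa-1,3,5-trien-1-one (dienylketene, ketene carbon and vinyl group cis) | O=C=C(c1ccc(O[Si](C)(C)C(C)(C)C)cc1)/C(O[Si](C(C)C)(C(C)C)C(C)C)=C\C(=C)c1ccc(O[Si](C)(C)C(C)(C)C)cc1 | intermediate
13 | 2,5-bis[4-(tert-butyldimethylsilyloxy)phenyl]-3-(triisopropylsilyloxy)cyclohexa-2,4-dien-1-one | O=C1CC(c2ccc(O[Si](C)(C)C(C)(C)C)cc2)=CC(O[Si](C(C)C)(C(C)C)C(C)C)=C1c1ccc(O[Si](C)(C)C(C)(C)C)cc1 | intermediate
14 | 2,5-bis[4-(tert-butyldimethylsilyloxy)phenyl]-3-(triisopropylsilyloxy)phenol | Oc1cc(-c2ccc(O[Si](C)(C)C(C)(C)C)cc2)cc(O[Si](C(C)C)(C(C)C)C(C)C)c1-c1ccc(O[Si](C)(C)C(C)(C)C)cc1 | intermediate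
15 | 3,6-bis[4-(tert-butyldimethylsilyloxy)phenyl]-2-(triisopropylsilyloxy)-1,4-benzoquinone | CC(C)[Si](OC1=C(c2ccc(O[Si](C)(C)C(C)(C)C)cc2)C(=O)C=C(c2ccc(O[Si](C)(C)C(C)(C)C)cc2)C1=O)(C(C)C)C(C)C | intermediate
16 | 2-hydroxy-3,6-bis[4-(tert-butyldimethylsilyloxy)phenyl]-1,4-benzoquinone | OC1=C(c2ccc(O[Si](C)(C)C(C)(C)C)cc2)C(=O)C=C(c2ccc(O[Si](C)(C)C(C)(C)C)cc2)C1=O | intermediate
17 | 2-acetoxy-3,6-bis[4-(tert-butyldimethylsilyloxy)phenyl]-1,4-benzoquinone | CC(=O)OC1=C(c2ccc(O[Si](C)(C)C(C)(C)C)cc2)C(=O)C=C(c2ccc(O[Si](C)(C)C(C)(C)C)cc2)C1=O | intermediate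
18 | neonambiquinone A, 2-acetoxy-3,6-bis(4-hydroxyphenyl)-1,4-benzoquinone | CC(=O)OC1=C(c2ccc(O)cc2)C(=O)C=C(c2ccc(O)cc2)C1=O | target

**Step count**

Total steps: 9. Longest linear sequence: 8 (steps 1, 3, 4, 5, 6, 7, 8, 9); step 2 is the second branch.

**Steps most likely to fail**

Step 5 (key benzannulation). The aryl group on the nucleophilic alkyne carbon may slow the capture of the vinylketene. Ketene dimerisation, acylation of the product phenol by the ketene, or thermal rearrangement of the siloxyalkyne to a silylketene could then take over. The fallback builds the same ring by a Moore rearrangement of a squarate-derived cyclobutenone; it sets out from alkyne 2 and comes back at hydroxyquinone 16.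
- Alkyne 2 would undergo Markovnikov bromoboration with B-bromo-9-borabicyclo[3.3.1]nonane and protodeboronation with AcOH to give 1-(1-bromovinyl)-4-(tert-butyldimethylsilyloxy)benzene F1.
- Bromine–lithium exchange (t-BuLi, THF, −78 °C) would give 1-[4-(tert-butyldimethylsilyloxy)phenyl]vinyllithium F2.
- Separately, 4-(tert-butyldimethylsilyloxy)phenyllithium F3, made from commercial (4-bromophenoxy)(tert-butyl)dimethylsilane and n-BuLi, would add to commercial diisopropyl squarate to give 4-[4-(tert-butyldimethylsilyloxy)phenyl]-4-hydroxy-2,3-diisopropoxycyclobut-2-en-1-one F4.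
- Catalytic aqueous HCl in CH2Cl2 would rearrange F4 to 3-[4-(tert-butyldimethylsilyloxy)phenyl]-4-isopropoxycyclobut-3-ene-1,2-dione F5.
- F2 should add to the more electrophilic carbonyl of F5, the one next to the alkoxy-bearing carbon, to give 2-[4-(tert-butyldimethylsilyloxy)phenyl]-4-{1-[4-(tert-butyldimethylsilyloxy)phenyl]vinyl}-4-hydroxy-3-isopropoxycyclobut-2-en-1-one F6.
- Heating in p-xylene at 140 °C should give 2,5-bis[4-(tert-butyldimethylsilyloxy)phenyl]-3-isopropoxybenzene-1,4-diol F7.
- Ag2O would oxidise F7 to 3,6-bis[4-(tert-butyldimethylsilyloxy)phenyl]-2-isopropoxy-1,4-benzoquinone F8.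
- BCl3 (CH2Cl2, −78 °C) would cleave the isopropyl vinylogous ester to give 16.

Step 9 (final desilylation). The enol acetate is a vinylogous anhydride; during the slow cleavage of the aryl silyl ethers it may be hydrolysed or its acetyl group may move to a liberated phenol. The fallback reverses the order of deprotection and acetylation; it sets out from 16 and comes back at target 18.
- HF·pyridine in THF would remove both silyl groups from 16 to give 2-hydroxy-3,6-bis(4-hydroxyphenyl)-1,4-benzoquinone F9.
- The enolic hydroxyl is several pKa units more acidic than the phenols, so one equivalent of i-Pr2NEt (THF, −78 °C) would ionise it alone.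
- One equivalent of acetyl chloride (−78 → −20 °C) should then acylate only that oxygen, and no free base would remain to catalyse acetyl transfer.

Step 6 (para-oxidation). The para carbon C1 is flanked by the bulky triisopropylsilyloxy group and an aryl ring, so coupling with the nitroxyl radical may be slow and the lipophilic phenol may be recovered or over-oxidised. The fallback oxidises the less hindered ortho carbon instead; it sets out from 14 and comes back at 16.
- IBX in DMF at 23 °C should deliver oxygen to the only free ortho carbon and give 3,6-bis[4-(tert-butyldimethylsilyloxy)phenyl]-5-(triisopropylsilyloxy)cyclohexa-3,5-diene-1,2-dione F10.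
- Aqueous HCl (1 M) in THF would then remove the ring silyl group, and the resulting hydroxy-ortho-quinone tautomerises to the 2-hydroxy-1,4-quinone.
- Because the two aryl groups are identical and lie on the symmetry axis of the resorcinol core, this tautomer is 16 itself.

**Further compounds**

F1 | step 5 | 1-(1-bromovinyl)-4-(tert-butyldimethylsilyloxy)benzene | C=C(Br)c1ccc(O[Si](C)(C)C(C)(C)C)cc1
F2 | step 5 | 1-[4-(tert-butyldimethylsilyloxy)phenyl]vinyllithium | [Li]C(=C)c1ccc(O[Si](C)(C)C(C)(C)C)cc1
F3 | step 5 | 4-(tert-butyldimethylsilyloxy)phenyllithium | [Li]c1ccc(O[Si](C)(C)C(C)(C)C)cc1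
F4 | step 5 | 4-[4-(tert-butyldimethylsilyloxy)phenyl]-4-hydroxy-2,3-diisopropoxycyclobut-2-en-1-one | CC(C)OC1=C(OC(C)C)C(O)(c2ccc(O[Si](C)(C)C(C)(C)C)cc2)C1=O
F5 | step 5 | 3-[4-(tert-butyldimethylsilyloxy)phenyl]-4-isopropoxycyclobut-3-ene-1,2-dione | CC(C)OC1=C(c2ccc(O[Si](C)(C)C(C)(C)C)cc2)C(=O)C1=O
F6 | step 5 | 2-[4-(tert-butyldimethylsilyloxy)phenyl]-4-{1-[4-(tert-butyldimethylsilyloxy)phenyl]vinyl}-4-hydroxy-3-isopropoxycyclobut-2-en-1-one | CC(C)OC1=C(c2ccc(O[Si](C)(C)C(C)(C)C)cc2)C(=O)C1(O)C(=C)c1ccc(O[Si](C)(C)C(C)(C)C)cc1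
F7 | step 5 | 2,5-bis[4-(tert-butyldimethylsilyloxy)phenyl]-3-isopropoxybenzene-1,4-diol | CC(C)Oc1c(O)c(-c2ccc(O[Si](C)(C)C(C)(C)C)cc2)cc(O)c1-c1ccc(O[Si](C)(C)C(C)(C)C)cc1
F8 | step 5 | 3,6-bis[4-(tert-butyldimethylsilyloxy)phenyl]-2-isopropoxy-1,4-benzoquinone | CC(C)OC1=C(c2ccc(O[Si](C)(C)C(C)(C)C)cc2)C(=O)C=C(c2ccc(O[Si](C)(C)C(C)(C)C)cc2)C1=O
F9 | step 9 | 2-hydroxy-3,6-bis(4-hydroxyphenyl)-1,4-benzoquinone | OC1=C(c2ccc(O)cc2)C(=O)C=C(c2ccc(O)cc2)C1=O
F10 | step 6 | 3,6-bis[4-(tert-butyldimethylsilyloxy)phenyl]-5-(triisopropylsilyloxy)cyclohexa-3,5-diene-1,2-dione | O=C1C(=O)C(c2ccc(O[Si](C)(C)C(C)(C)C)cc2)=CC(O[Si](C(C)C)(C(C)C)C(C)C)=C1c1ccc(O[Si](C)(C)C(C)(C)C)cc1
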